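Amounts first: each set-up takes in the same 2.0 M of starting material, and the question is what part of it ends as target.

in all of them: starting material 2.0 M

| flask | time | remark |
|---|---|---|
| alder | 80 min | a closed flask charged with all of it at once and left for 80 min |
| cedar | 80 min | a tube with plug flow, the mixed feed as stated, residence time 80 min |
| elm |  | one stirred flow tank at steady state, fed with the mixture as stated, mean residence time 80 min |

    starting material → intermediate A (k1 = 4.19 × 10⁻⁴ /s)
    starting material → target (k2 = 3.27 × 10⁻⁴ /s)
    starting material → side product (k3 = 0.00107 /s)
    intermediate A ⇌ intermediate B (K4 = 3.96, k4 = 2.52 × 10⁻⁵ /s)

- the stated concentrations are those of everything mixed, before any reaction; amounts are the same in each set-up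
- run time (alder): 80 min

* the set-up with the highest amount of target at the outlet or at the end, in percent of the starting material put in ("none" if the first two lie within 2 percentage points) (alder / cedar / elm / none)
* amount of target at the outlet or at the end, in percent of the starting material put in, alder
* amount of target at the outlet or at the end, in percent of the starting material put in, cedar
* amount of target at the outlet or at the end, in percent of the starting material put in, elm

**Turnovers counted.** The number of turnovers is 8.72: the rate constants out of the starting material, summed, times the time held. This is the Damköhler number. Every step out of the starting material runs at its constant times [starting material], so the target takes a fixed share of what reacts, 18.0 %. Intermediate A and intermediate B exchange with each other and return nothing to the starting material, so they stay out of the count.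

**The opposite outcome.** A clear winner needs the top two set-ups to part by more than 2 percentage points. In alder and in cedar each portion of liquid reacts unmixed for 80 min, so both follow one equation over one time. Both leave a fraction exp(−turnovers) of the starting material, 0.0163 %, and give 18.0 % target, so their gap is nil. A clear winner then has to be elm, standing above them by more than 2 points. Its liquid is mixed, so it leaves 1/(1 + turnovers), or 10.3 %, unreacted. With the same share it gives 16.2 %, less than alder. My reckoning therefore says none.

**The forecast.** It gave 18 % for alder, 18 % for cedar, 16.2 % for elm and none as best, on these grounds: “the target always takes a fixed share”.

**The simulation.** It gives 18.0 % for alder, 18.0 % for cedar, 16.2 % for elm and none as best.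

**What ran.** In alder the steps out of the starting material ran side by side through 8.72 turnovers, leaving 58.9 % side product and 20.8 % intermediate A beside the target, while in elm the same steps ran at one steady [starting material] of 0.206 M. Alder at 11.8 min, after 1.28 turnovers, held 13.0 % target by the count, 5 points below its end value.

The rate constants are made up, and the outcome is calculated.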